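## Retrosynthetic overview

1. Numbering: ring B is C1H2–C2(Br)=C3(Me)–C4H2–C5H2, the spiro atom is C6, and ring A is C7(Me)=C8H–C9H(OH)–C10H(Br)–C11Me2. The target is (6S,9S,10S)-15.
2. C9–OH and C10–Br come from anti bromohydrin formation on the ring A diene of triene 12. Triene 12 comes from allylic bromide 11 by loss of HBr.
3. Ring B is closed last, through C1–C2. Bromide 11 is an isomer of vinylcyclopropane 7, in which C1 is the CH2 of a temporary cyclopropane (C1–C6–C7) and C2 is the CBr2 carbon of a gem-dibromoalkene. A bromine-atom chain opens the three-membered ring, closes ring B and moves one bromine from C2 to C9.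
4. Enabling feature: C1 lies between the quaternary spiro C6 and the vinylic C2. C6 has no β-hydrogen and is homoallylic to C7=C8, which is the retron of a cyclopropylcarbinyl radical opening. The C2(Br)=C3(Me) unit is a CBr2=C(Me) group that has lost one bromine.
5. Compound 7 comes from dihydro-β-ionone 1 (ring A and 13 of the 15 carbons), CBr4 (C2) and CH2I2 (C1). C6 is set by CBS reduction and hydroxyl-directed cyclopropanation. Ring order: A (bought), cyclopropane (temporary), B.

Key step: step 7

Assumption: C9 in 8–11 is drawn for bromine addition anti to the angular methyl group. This has no consequence, because C9 becomes sp2 in step 8.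

## Route

Step 1
Reactants: 1 dihydro-β-ionone, 4-(2,6,6-trimethylcyclohex-1-en-1-yl)butan-2-one
Product: 2 2,4,4-trimethyl-3-(3-oxobutyl)cyclohex-2-en-1-one
Conditions: Rh2(cap)4 (dirhodium tetracaprolactamate, 1 mol%), t-BuOOH (70% aq.), K2CO3, CH2Cl2, rt
Reagents that add atoms: tert-butyl hydroperoxide, CC(C)(C)OO
Why: Radical allylic C–H oxidation to the enone (dirhodium caprolactamate/t-BuOOH type) should pick the ring CH2 next to the methyl-bearing alkene carbon, the only unhindered secondary allylic position, because the allylic CH2 of the side chain is shielded by the adjacent gem-dimethyl carbon; no stereocentre is formed.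

Step 2
Reactants: 2 2,4,4-trimethyl-3-(3-oxobutyl)cyclohex-2-en-1-one
Product: 3 3-(4,4-dibromo-3-methylbut-3-en-1-yl)-2,4,4-trimethylcyclohex-2-en-1-one
Conditions: CBr4, PPh3, PhMe, reflux
Reagents that add atoms: carbon tetrabromide, BrC(Br)(Br)Br
Why: Ramirez gem-dibromoolefination: Ph3P=CBr2 made in the flask attacks the unhindered methyl ketone, while the conjugated carbonyl group flanked by a fully substituted alkene stays untouched; no stereocentre is formed.

Step 3
Reactants: 3 3-(4,4-dibromo-3-methylbut-3-en-1-yl)-2,4,4-trimethylcyclohex-2-en-1-one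
Product: 4 (1S)-3-(4,4-dibromo-3-methylbut-3-en-1-yl)-2,4,4-trimethylcyclohex-2-en-1-ol
Conditions: (R)-Me-CBS (20 mol%), BH3·SMe2, THF, −30 °C
Reagents that add atoms: none
Why: Corey–Bakshi–Shibata reduction: the fully substituted alkene arm is the large group and the ring CH2 the small one, so the (R)-oxazaborolidine–borane complex should deliver hydride to the face that gives the (1S) alcohol, and the electron-poor dibromoalkene is not hydroborated.

Step 4
Reactants: 4 (1S)-3-(4,4-dibromo-3-methylbut-3-en-1-yl)-2,4,4-trimethylcyclohex-2-en-1-ol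
Product: 5 (1R,2S,6R)-6-(4,4-dibromo-3-methylbut-3-en-1-yl)-1,5,5-trimethylbicyclo[4.1.0]heptan-2-ol (cyclopropane CH2 cis to OH)
Conditions: Et2Zn, CH2I2, CH2Cl2, −10 °C to rt
Reagents that add atoms: diiodomethane, ICI
Why: Hydroxyl-directed Simmons–Smith cyclopropanation (Furukawa variant): the zinc alkoxide guides the carbenoid to the electron-rich tetrasubstituted alkene on the face of the OH group, which sets both ring-fusion centres (the later spiro C6 among them) from the carbinol centre, and the electron-poor dibromoalkene does not react.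

Step 5
Reactants: 5 (1R,2S,6R)-6-(4,4-dibromo-3-methylbut-3-en-1-yl)-1,5,5-trimethylbicyclo[4.1.0]heptan-2-ol
Product: 6 O-[(1R,2S,6R)-6-(4,4-dibromo-3-methylbut-3-en-1-yl)-1,5,5-trimethylbicyclo[4.1.0]heptan-2-yl] S-methyl dithiocarbonate
Conditions: NaH, CS2, then MeI, THF, 0 °C to rt
Reagents that add atoms: carbon disulfide, S=C=S; iodomethane, CI
Why: Xanthate formation (first half of a Chugaev elimination) takes place at oxygen, so all three stereocentres are kept, and the vinylic bromides carry no hydrogen that NaH could remove.

Step 6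
Reactants: 6 O-alkyl S-methyl dithiocarbonate of 5
Product: 7 (1S,6R)-6-(4,4-dibromo-3-methylbut-3-en-1-yl)-1,5,5-trimethylbicyclo[4.1.0]hept-2-ene
Conditions: o-dichlorobenzene, 180 °C
Reagents that add atoms: none
Why: Chugaev syn-elimination through a six-membered cyclic transition state takes the only β-hydrogens (ring CH2) without a free cyclopropylcarbinyl cation, as known for the preparation of vinylcyclopropanes from cyclopropyl carbinols; the two ring-fusion centres are untouched.

Step 7
Reactants: 7 (1S,6R)-6-(4,4-dibromo-3-methylbut-3-en-1-yl)-1,5,5-trimethylbicyclo[4.1.0]hept-2-ene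
Product: 11 (6R,9S)-2,9-dibromo-3,7,11,11-tetramethylspiro[5.5]undeca-2,7-diene, via cyclopropylcarbinyl radical 8 (not isolated), via ring-opened primary radical 9 (not isolated), via tertiary dibromoalkyl radical 10 (not isolated)
Conditions: cinnamyl bromide (10 mol%), 4CzIPN (1 mol%), 1,2-epoxybutane (HBr trap), PhH, 0.005 M, 450 nm LED, rt
Reagents that add atoms: none
Why: Proposed new method: a bromine atom, started by sensitised homolysis of the catalytic cinnamyl bromide, adds reversibly to C9 of the C8=C9 alkene of 7 and gives cyclopropylcarbinyl radical 8, whose singly occupied orbital overlaps with the exocyclic C7–C1 bond of the three-membered ring, so that 8 opens to the C7=C8 alkene and the primary radical 9; 9 adds to the CBr2 carbon of the side-chain alkene and the tertiary radical 10 expels a bromine atom that carries the chain, so 7 isomerises to 11 and one bromine moves from C2 to C9. The closest known reaction types are the bromine-radical-catalysed ring-opening cycloadditions of vinylcyclopropanes, the ring opening–cyclisation cascades of bicyclo[4.1.0]heptyl radicals that give spirocycles, and the addition–elimination of alkyl radicals on halogenated alkenes; their union on a gem-dibromoalkene is new. Ring B is closed in the 6-endo-trig mode at C2 (radical vinylic substitution), and the temporary cyclopropane is the only ring that is opened. The configuration of C6 is not made here but carried over from 5, because the bonds from C6 to C1, C5, C7 and C11 all stay intact; the new centre C9 is expected to form by bromine addition anti to the angular methyl group and is erased in step 8. The step needs exocyclic instead of endocyclic cyclopropane cleavage (secured by orbital overlap in the half-chair of 8), 6-endo instead of 5-exo attack (C3 is fully substituted, the 5-exo adduct has no leaving group in β position and can only revert, whereas 10 loses bromine irreversibly) and a long-lived radical 9 (C6 is quaternary, so 9 has no β-hydrogen to lose, and high dilution in benzene with an HBr trap suppresses hydrogen and bromine transfer).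

Step 8
Reactants: 11 (6R,9S)-2,9-dibromo-3,7,11,11-tetramethylspiro[5.5]undeca-2,7-diene
Product: 12 (6S)-2-bromo-3,7,11,11-tetramethylspiro[5.5]undeca-2,7,9-triene
Conditions: DBU, PhMe, 80 °C
Reagents that add atoms: none
Why: E2 dehydrobromination: DBU takes a C10 hydrogen anti to the allylic C9 bromide and gives the conjugated ring A diene, the vinylic C2 bromide is inert to base, C9 loses its stereocentre and C6 is untouched (its descriptor changes only through the priority rules).

Step 9
Reactants: 12 (6S)-2-bromo-3,7,11,11-tetramethylspiro[5.5]undeca-2,7,9-triene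
Product: 15 (6S,9S,10S)-2,10-dibromo-3,7,11,11-tetramethylspiro[5.5]undeca-2,7-dien-9-ol, via bromonium ion 13 (not isolated), via oxonium adduct 14 (not isolated)
Conditions: NBS, acetone/H2O, 0 °C
Reagents that add atoms: N-bromosuccinimide, O=C1CCC(=O)N1Br; water, O
Why: Bromohydrin formation on a 1,3-diene: Br+ goes to the diene terminus C10 because this gives the allyl cation that is stabilised by the C7 methyl group, water opens the bromonium ion anti at allylic C9, which secures the trans (9S,10S) relation, the deactivated ring B bromoalkene stays out, and the choice of the diene face syn to C1 rests on substrate control by C6 only, which is expected to be modest (see risks).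

## Compound list

1 | dihydro-β-ionone | CC(=O)CCC1=C(C)CCCC1(C)C | starting material
2 | 2,4,4-trimethyl-3-(3-oxobutyl)cyclohex-2-en-1-one | CC(=O)CCC1=C(C)C(=O)CCC1(C)C | intermediate
3 | 3-(4,4-dibromo-3-methylbut-3-en-1-yl)-2,4,4-trimethylcyclohex-2-en-1-one | CC(CCC1=C(C)C(=O)CCC1(C)C)=C(Br)Br | intermediate
4 | (1S)-3-(4,4-dibromo-3-methylbut-3-en-1-yl)-2,4,4-trimethylcyclohex-2-en-1-ol | CC(CCC1=C(C)[C@@H](O)CCC1(C)C)=C(Br)Br | intermediate
5 | (1R,2S,6R)-6-(4,4-dibromo-3-methylbut-3-en-1-yl)-1,5,5-trimethylbicyclo[4.1.0]heptan-2-ol | CC(CC[C@]12C[C@@]1(C)[C@@H](O)CCC2(C)C)=C(Br)Br | intermediate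
6 | S-methyl xanthate of 5 | CC(CC[C@]12C[C@@]1(C)[C@@H](OC(=S)SC)CCC2(C)C)=C(Br)Br | intermediate
7 | (1S,6R)-6-(4,4-dibromo-3-methylbut-3-en-1-yl)-1,5,5-trimethylbicyclo[4.1.0]hept-2-ene | CC(CC[C@]12C[C@@]1(C)C=CCC2(C)C)=C(Br)Br | intermediate
8 | C8-centred cyclopropylcarbinyl radical, 9-bromo | CC(CC[C@]12C[C@@]1(C)[CH][C@@H](Br)CC2(C)C)=C(Br)Br | intermediate
9 | C1-centred primary radical | CC1=C[C@@H](Br)CC(C)(C)[C@]1([CH2])CCC(C)=C(Br)Br | intermediate
10 | C3-centred tertiary radical, 2,2-dibromo | CC1=C[C@@H](Br)CC(C)(C)[C@]12CC[C](C)C(Br)(Br)C2 | intermediate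
11 | (6R,9S)-2,9-dibromo-3,7,11,11-tetramethylspiro[5.5]undeca-2,7-diene | CC1=C[C@@H](Br)CC(C)(C)[C@]12CCC(C)=C(Br)C2 | intermediate
12 | (6S)-2-bromo-3,7,11,11-tetramethylspiro[5.5]undeca-2,7,9-triene | CC1=CC=CC(C)(C)[C@]12CCC(C)=C(Br)C2 | intermediate
13 | C9–C10 bromonium ion on the face syn to C1 | CC1=C[C@H]2[Br+][C@H]2C(C)(C)[C@]13CCC(C)=C(Br)C3 | intermediate
14 | C9 oxonium adduct of 13 and water | CC1=C[C@H]([OH2+])[C@@H](Br)C(C)(C)[C@]12CCC(C)=C(Br)C2 | intermediate
15 | (6S,9S,10S)-2,10-dibromo-3,7,11,11-tetramethylspiro[5.5]undeca-2,7-dien-9-ol | CC1=C[C@H](O)[C@@H](Br)C(C)(C)[C@]12CCC(C)=C(Br)C2 | target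

Total step count: 9. Longest linear sequence: 9.

## Steps most likely to fail

**Step 7.** The 6-endo addition of the neopentyl radical to the crowded CBr2 terminus may be too slow. The chain would then die by bromine or hydrogen transfer, or endocyclic cleavage of the cyclopropane could take over.

The fallback splits the cascade into known operations.
- From 7, radical 1,5-dibromination (Br2 added slowly, hν, PhCF3, −20 °C) catches the ring-opened radical as (3S,6R)-3-bromo-6-(bromomethyl)-6-(4,4-dibromo-3-methylbut-3-en-1-yl)-1,5,5-trimethylcyclohex-1-ene F1.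
- DBU removes the allylic HBr and gives (6S)-6-(bromomethyl)-6-(4,4-dibromo-3-methylbut-3-en-1-yl)-1,5,5-trimethylcyclohexa-1,3-diene F2.
- A nickel-catalysed reductive alkyl–alkenyl cross-electrophile coupling (NiBr2·glyme, 4,4′-di-tert-butyl-2,2′-bipyridine, Mn powder, NaI, DMA) closes C1–C2. The route is rejoined at 12.

**Step 9.** Facial selectivity of bromonium formation relative to C6 may be poor, and water may be captured at C7 (1,4-addition).

The fallback puts the face under catalyst control.
- From 12, Jacobsen–Katsuki epoxidation of the cis-disubstituted C9=C10 alkene gives the 9,10-epoxide on the face syn to C5 F3. Conditions: the matching antipode of [N,N′-bis(3,5-di-tert-butylsalicylidene)cyclohexane-1,2-diaminato]manganese chloride, NaOCl, 4-phenylpyridine N-oxide.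
- LiBr/AcOH opens the epoxide at allylic C9 with inversion and gives the regioisomeric 9-bromo-10-ol F4.
- Tf2O/2,6-lutidine gives its C10 triflate F5.
- In aqueous acetone the neighbouring C9 bromine displaces the triflate from the back (anchimeric assistance). Water then opens the bromonium ion at allylic C9, which rejoins the route at 15.

**Step 6.** The cyclopropylcarbinyl xanthate may ionise at the pyrolysis temperature, with oxygen-to-sulfur rearrangement or ring opening.

The fallback goes through the ketone.
- From 5, Dess–Martin oxidation gives the cyclopropyl ketone F6.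
- TsNHNH2 gives its tosylhydrazone F7.
- A Shapiro-type elimination with LDA gives 7. An amide base, not an alkyllithium, is used so that the vinylic bromides are spared.

## Further compounds

F1 | step 7 | (3S,6R)-3-bromo-6-(bromomethyl)-6-(4,4-dibromo-3-methylbut-3-en-1-yl)-1,5,5-trimethylcyclohex-1-ene | CC1=C[C@@H](Br)CC(C)(C)[C@]1(CBr)CCC(C)=C(Br)Br
F2 | step 7 | (6S)-6-(bromomethyl)-6-(4,4-dibromo-3-methylbut-3-en-1-yl)-1,5,5-trimethylcyclohexa-1,3-diene | CC1=CC=CC(C)(C)[C@]1(CBr)CCC(C)=C(Br)Br
F3 | step 9 | 9,10-epoxide of 12 on the face syn to C5 | CC1=C[C@@H]2O[C@@H]2C(C)(C)[C@]13CCC(C)=C(Br)C3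
F4 | step 9 | 2,9-dibromo-3,7,11,11-tetramethylspiro[5.5]undeca-2,7-dien-10-ol, Br syn to C1, OH syn to C5 | CC1=C[C@@H](Br)[C@H](O)C(C)(C)[C@]12CCC(C)=C(Br)C2
F5 | step 9 | C10 triflate of F4 | CC1=C[C@@H](Br)[C@H](OS(=O)(=O)C(F)(F)F)C(C)(C)[C@]12CCC(C)=C(Br)C2
F6 | step 6 | (1R,6R)-6-(4,4-dibromo-3-methylbut-3-en-1-yl)-1,5,5-trimethylbicyclo[4.1.0]heptan-2-one | CC(CC[C@]12C[C@@]1(C)C(=O)CCC2(C)C)=C(Br)Br
F7 | step 6 | tosylhydrazone of F6 | CC(CC[C@]12C[C@@]1(C)C(=NNS(=O)(=O)c3ccc(C)cc3)CCC2(C)C)=C(Br)Br
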